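## The problem

The target 16 is a 2-arylchromen-4-one. Ring A and the pyranone ring C share the C4a–C8a bond, and ring B sits on C2 through the C2–C1' bond, which is flanked by the 2'-methoxy and the 6'-hydroxy group, so ring B is twisted out of the chromone plane and shields C2 and C3. There is no stereocentre; the difficulty is constitutional: seven oxygen substituents on two benzene rings, of which exactly two (O5 and O6') are free phenols. The 5-hydroxyl is hydrogen-bonded to the C4 carbonyl and can travel as a methyl ether that a chelating Lewis acid singles out at the end, whereas O6' has no such handle and needs its own protecting group throughout. Several features forbid rough treatment: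

- Both rings are very electron-rich and each has one free position (C8, C5') open to electrophiles and oxidants.
- A benzylic carbon on the 2,4,6-trioxygenated ring B ionises readily in acid.
- 2,6-Dioxygenated benzoic acids decarboxylate.
- A flavone with a free ortho-hydroxyl on ring B can open at O1–C2 in hot acid or base and reclose through that hydroxyl (Wessely–Moser-type isomerisation), which would exchange rings A and B.

Two structural features are exploited. C3 is a lone CH between the C4 carbonyl and the aryl-bearing C2, so ring C is a 2-aryl-3-oxybenzofuran with one carbon inserted into its C2=C3 bond. Each aryl half is 3,4,5-trimethoxyphenol carrying one carbon ortho to its hydroxyl (C4 on ring A, C2 on ring B), so one ortho-formylated phenol can supply both halves.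

## Retrosynthesis

**16 ⇒ 15 (O5–methyl).** The 5-hydroxyl of 16 is traced back to the methyl ether 15. This is preferred over a separate protecting group on O5 because chelation to the C4 carbonyl already distinguishes this methyl from the other five, and because it lets ring A come from a phenol with three identical methoxy groups. The forward reaction must remove exactly one methyl group without water or heat, since the 6'-hydroxyl is then free.

**15 ⇒ 14 (C3–Br and O6'–benzyl).** The C3 hydrogen and the 6'-hydroxyl of 15 are traced back to a C3 bromine and a benzyl ether in 14. The bromine is the unavoidable trace of the carbene used earlier. Benzyl is chosen for O6' because both groups then fall in one hydrogenolysis; an acetal or isopropyl ether would cost a separate operation. The forward step must leave the C2=C3 bond intact.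

**14 ⇒ 10 + 11 (C2–C3 and C3–C4, the key cut).** Both bonds to C3 are cut and C3 is excised as the carbon of bromoform 11, which leaves the 2-aryl-3-siloxybenzofuran 10. The classical cuts, C3–C4 by acyl transfer or C2–C3 by aldol condensation of an acetophenone, need a two-carbon unit on ring A and leave open whether a five- or six-membered ring closes. Here the five-membered ring is made on purpose and is then enlarged by exactly one atom, so the ring size is fixed by mechanism. The precursor is simpler by one carbon and has the two aryl halves joined only by ether and ester chemistry. The forward reaction requires the carbene from 11 to add to the enol ether bond of 10 and the adduct 12 to open at its internal bond through 13.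

**10 ⇒ 8 (benzofuran C2–C3 and O–Si).** The furan bond between the aryl-bearing carbon and the oxygen-bearing carbon is cut, together with the silyl ether, which leads through enolate 9 to the benzyl aryl ether 8 carrying an ortho ester. Both carbons are already present at the right oxidation levels (a benzylic CH2 and a CO2Me), so no further carbon has to be brought in. This bond is a temporary tether: it is broken again in the key step. The forward step asks for benzylic deprotonation next to an ester and O-silylation of a crowded enolate. A tert-butyldimethylsilyl group is chosen in place of trimethylsilyl so that 10 can be purified and does not lose silicon to tert-butoxide before the carbene arrives.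

**8 ⇒ 5 + 7 (O–CH2).** The ether bond that becomes O1–C2 is cut to the benzyl alcohol 5 and the salicylate 7. A redox condensation is preferred to alkylation with a halide because the halide of this 2,4,6-trioxygenated benzyl system is too labile to handle. The precursors are two simple, separately made arenes.

**5 and 7 ⇒ 2 ⇒ 1.** Alcohol 5 comes from aldehyde 4 by reduction and 4 from aldehyde 2 and benzyl bromide 3. Ester 7 comes from acid 6, and 6 from the same aldehyde 2 by oxidation. Aldehyde 2 is the ortho-formylation product of commercial 3,4,5-trimethoxyphenol 1, in which both ortho positions are equivalent and the para position is blocked. One aldehyde, reduced on one arm and oxidised on the other, supplies C2 and C4 of ring C with their aryl rings.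

## Roads not taken

**Alternative 1: ring B by benzannulation.**
- Cut: C1'–C2', C2'–C3' and C5'–C6', so that ring B is built last on a finished chromone.
- Forward key step: the chromone-bound silyl ynol ether A2 is heated with the cyclobutenone A3 (Danheiser benzannulation). Four-electron opening of A3 to a vinylketene, [2+2] addition to the ynol ether, opening of the new cyclobutenone and six-electron closure would give A1, with the 2'-oxygen as a free phenol and the 6'-oxygen as a silyl ether.
- Merits: the regiochemistry follows from ketene and ynol ether polarity, the two ortho oxygens emerge differentiated, and the union is convergent.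
- Weak points: A2 is a push–pull alkyne conjugated to the chromone carbonyl, which lowers its reactivity toward the ketene and makes its preparation by ynolate chemistry next to an enone awkward. A3 carries a methoxy group on its sp3 carbon and can lose methanol. After the annulation, 2'-O-methylation, desilylation and 5-O-demethylation still remain, and the chromone half must be built separately.
- Comparison: in differentiating O2' from O6' this road is as good as the chosen plan, and it would be the better one if ring B analogues with other substitution patterns were wanted. For this target ring B is the cheapest part of the chosen plan (three routine steps from 1), so the chosen plan sets commercial precursors and a shorter sequence against it.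

**Alternative 2: ring A by Dieckmann aromatisation.**
- Cut: C5–C6 of ring A, leading back to the pyranone A5 with an ester on the future C4a and a 3-methoxy-2-oxopropyl chain on the future C8a.
- Forward key step: NaOMe in methanol forms the enolate at the methoxy-bearing carbon, which attacks the ester carbonyl; the new six-membered ring enolises to the aromatic 5,7-diol A4.
- Merits: the 5-hydroxyl is free by construction, so no Lewis acid demethylation is needed. The unchelated 7-hydroxyl can be methylated selectively, and debenzylation then finishes the synthesis.
- Weak points: A5 is a trisubstituted 4-pyranone with four carbonyl-type carbons; its assembly takes many steps through polycarbonyl intermediates that can close in other ways. In the key step methoxide can add to the pyranone, and the more acidic methylene between the pyranone and the ketone is deprotonated first, so the productive enolate is the minor one.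
- Comparison: the endgame of this road is better than that of the chosen plan, which needs the selective demethylation of step 10. The chosen plan sets against it a front end in which both aromatic rings arrive fully oxygenated from one phenol in two or three routine steps each.

**Alternative 3: carbonylative three-component annulation.**
- Cut: C4a–C4, C4–C3 and O1–C2, leading to the iodophenol A7, carbon monoxide and the arylalkyne A8.
- Forward key step: PdCl2(PPh3)2, CO and Et2NH. Oxidative addition of A7 to zerovalent palladium, CO insertion and coupling with A8 give an ynone; the amine adds to it and the phenol closes ring C in the 6-endo sense to give A6.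
- Merits: this is the shortest road. A7 is one iodination from 1 and A8 one homologation from 4, so the target would be reached in about seven steps, three fewer than the chosen plan, and with the same two final deprotections.
- Weak points: the iodine of A7 sits between a hydroxyl and a methoxy group on a ring with four donors, so oxidative addition is slow and loss of iodine competes. Coupling without CO followed by closure would give a 2-arylbenzofuran. The β-carbon of the ynone is shielded by the di-ortho-substituted ring B, which disfavours the amine addition that steers closure to the flavone and favours 5-exo closure to an aurone.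
- Comparison: if the hindered partners coupled cleanly, this road would be better in step count and convergence. The chosen plan is longer but uses no metal-catalysed coupling at a doubly hindered centre, and it fixes the size of ring C by inserting exactly one carbon into a preformed five-membered ring.

Key step: step 8

Remark on the chemistry: 16 has no stereocentre, so its SMILES carries no stereodescriptor; the stereogenic compounds met on the way (12, F4, F5, F6, A3) are racemic and are written without descriptors.

## Route

Step 1
Reactants: 1 3,4,5-trimethoxyphenol
Product: 2 6-hydroxy-2,3,4-trimethoxybenzaldehyde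
Conditions: MgCl2, Et3N, (CH2O)n, MeCN, reflux; then 1 M HCl
Reagents that add atoms: paraformaldehyde (as formaldehyde), C=O
Why: Casnati–Skattebøl ortho-formylation: the magnesium phenoxide delivers formaldehyde to the ortho carbon and a second formaldehyde oxidises the benzylic alkoxide by hydride transfer. The two ortho positions of 1 are equivalent and the para position is blocked, so a single aldehyde is expected.

Step 2
Reactants: 2 6-hydroxy-2,3,4-trimethoxybenzaldehyde; 3 benzyl bromide
Product: 4 6-(benzyloxy)-2,3,4-trimethoxybenzaldehyde
Conditions: K2CO3, DMF, rt → 50 °C
Reagents that add atoms: none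
Why: Williamson ether synthesis on the phenoxide of a salicylaldehyde. The benzyl group should survive hydride, lithium amide, silyl triflate and the carbene conditions and falls together with the C3 bromine in step 9.

Step 3
Reactants: 4 6-(benzyloxy)-2,3,4-trimethoxybenzaldehyde
Product: 5 [6-(benzyloxy)-2,3,4-trimethoxyphenyl]methanol
Conditions: NaBH4, MeOH–THF, 0 °C; aq. NaHCO3 work-up
Reagents that add atoms: none
Why: Borohydride reduction of an aryl aldehyde. The work-up is kept neutral because the 2,4,6-trioxygenated benzyl alcohol ionises under acid.

Step 4
Reactants: 2 6-hydroxy-2,3,4-trimethoxybenzaldehyde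
Product: 6 6-hydroxy-2,3,4-trimethoxybenzoic acid
Conditions: NaClO2, NaH2PO4, 2-methyl-2-butene, t-BuOH–H2O, 0 °C → rt
Reagents that add atoms: sodium chlorite, [Na+].[O-]Cl=O
Why: Lindgren–Pinnick oxidation: chlorous acid adds to the aldehyde and fragments to the acid and HOCl, which 2-methyl-2-butene intercepts before it can chlorinate the one free ring position. The buffered, cold conditions avoid decarboxylation of the 2,6-dioxygenated acid.

Step 5
Reactants: 6 6-hydroxy-2,3,4-trimethoxybenzoic acid
Product: 7 methyl 6-hydroxy-2,3,4-trimethoxybenzoate
Conditions: MeI, KHCO3, DMF, rt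
Reagents that add atoms: iodomethane, CI
Why: SN2 alkylation of the carboxylate; bicarbonate ionises the acid but not the hydrogen-bonded phenol. Hot acidic Fischer conditions are avoided because 6 would decarboxylate.

Step 6
Reactants: 5 [6-(benzyloxy)-2,3,4-trimethoxyphenyl]methanol; 7 methyl 6-hydroxy-2,3,4-trimethoxybenzoate
Product: 8 methyl 6-{[6-(benzyloxy)-2,3,4-trimethoxyphenyl]methoxy}-2,3,4-trimethoxybenzoate
Conditions: PPh3, DIAD, THF, 0 °C → rt
Reagents that add atoms: none
Why: Mitsunobu etherification of a primary benzylic alcohol with an acidic salicylate phenol. It avoids the labile benzylic halide, and the neutral medium preserves the acid-sensitive benzyl aryl ether that forms.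

Step 7
Reactants: 8 methyl 6-{[6-(benzyloxy)-2,3,4-trimethoxyphenyl]methoxy}-2,3,4-trimethoxybenzoate
Product: 10 tert-butyl({2-[6-(benzyloxy)-2,3,4-trimethoxyphenyl]-4,5,6-trimethoxy-1-benzofuran-3-yl}oxy)dimethylsilane, via lithium benzofuran-3-olate 9 (not isolated)
Conditions: LiN(iPr)2 (LDA, 2.5 equiv), THF, −78 → 0 °C; then TBSOTf, −78 → 0 °C
Reagents that add atoms: tert-butyldimethylsilyl trifluoromethanesulfonate, CC(C)(C)[Si](C)(C)OS(=O)(=O)C(F)(F)F
Why: Carbanionic cyclisation of a benzyl aryl ether onto an ortho ester (intramolecular Claisen-type acylation, 5-exo-trig), a known route to 2-arylbenzofuran-3(2H)-ones: the amide base removes a benzylic proton next to the aryloxy oxygen, helped by coordination to the ester and the flanking alkoxy groups, the anion adds to the ester and methoxide leaves. The second equivalent of base deprotonates the ketone to the aromatic 3-oxidobenzofuran 9, which the hard silyl triflate captures on oxygen; trapping in the same flask avoids isolating the air-sensitive ketone.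

Step 8
Reactants: 10 tert-butyl({2-[6-(benzyloxy)-2,3,4-trimethoxyphenyl]-4,5,6-trimethoxy-1-benzofuran-3-yl}oxy)dimethylsilane; 11 bromoform
Product: 14 2-[6-(benzyloxy)-2,3,4-trimethoxyphenyl]-3-bromo-5,6,7-trimethoxy-4H-chromen-4-one, via dibromocyclopropane adduct 12 (not isolated), via 4-siloxy-3-bromobenzopyrylium bromide 13 (not isolated)
Conditions: KOtBu, toluene–hexane, −20 °C → rt; aq. NaHCO3
Reagents that add atoms: none
Why: Deprotonation of 11 by KOtBu and loss of bromide give singlet dibromocarbene, an electrophile that adds in a concerted [2+1] fashion to the C2=C3 bond of 10, the only enol ether π bond present and far more nucleophilic than the alkoxyarenes, to give the cis-fused adduct 12 (racemic, its two stereocentres are transient). The bromine lying endo to the furan ring then departs while the bond shared by the three- and five-membered rings cleaves in a Woodward–Hoffmann-allowed disrotatory two-electron opening (cyclopropyl to allyl cation), assisted from both termini by the lone pairs of O1 and of the siloxy oxygen, which gives the aromatic pyrylium salt 13. Ring C therefore closes by one-carbon expansion of the furan and not by cyclisation of a chain: the carbene carbon becomes C3 and the new bonds are C2–C3 and C3–C4. Transfer of the silyl group from 13 to tert-butoxide, bromide or water leaves the pyranone 14, which has no stereocentre. The closest known reaction type is the dihalocarbene ring expansion of cyclic silyl enol ethers to 2-halo enones and of 1-siloxyindenes to 2-halo-1-naphthols, together with the Ciamician–Dennstedt expansion of indoles and benzofurans. The step needs chemoselective addition at the furan double bond and cleavage of the internal cyclopropane bond; the first is secured by the doubly oxygen-substituted character of C2=C3, the second because only internal cleavage gives a cation stabilised by both oxygens, and the tert-butyldimethylsilyl group keeps the enol ether intact until the carbene has added.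

Step 9
Reactants: 14 2-[6-(benzyloxy)-2,3,4-trimethoxyphenyl]-3-bromo-5,6,7-trimethoxy-4H-chromen-4-one
Product: 15 2-(6-hydroxy-2,3,4-trimethoxyphenyl)-5,6,7-trimethoxy-4H-chromen-4-one
Conditions: H2 (1 atm), Pd/C, NaOAc, EtOAc–MeOH, rt
Reagents that add atoms: none
Why: Palladium-catalysed hydrogenolysis cleaves the vinylic C3–Br bond and the benzyl ether in one operation; acetate takes up HBr and, unlike an amine base, does not retard benzyl ether cleavage. The C2=C3 bond is a vinylogous ester shielded by the di-ortho-substituted ring B and should resist saturation at one atmosphere.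

Step 10
Reactants: 15 2-(6-hydroxy-2,3,4-trimethoxyphenyl)-5,6,7-trimethoxy-4H-chromen-4-one
Product: 16 5-hydroxy-2-(6-hydroxy-2,3,4-trimethoxyphenyl)-6,7-dimethoxy-4H-chromen-4-one (5,6'-dihydroxy-6,7,2',3',4'-pentamethoxyflavone)
Conditions: BCl3, CH2Cl2, −78 → 0 °C; then aq. NaHCO3–MeOH
Reagents that add atoms: none
Why: Chelation-controlled demethylation: boron binds the C4 carbonyl and O5 in a six-membered chelate and chloride removes the 5-methyl group by SN2, while the five other methyl ethers lack this activation at low temperature. The medium is anhydrous and cold, so the flavone cannot open and reclose through the free 6'-hydroxyl; aqueous work-up hydrolyses the boron phenoxides.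

## Compound list

1 | 3,4,5-trimethoxyphenol | COc1cc(O)cc(OC)c1OC | starting material
2 | 6-hydroxy-2,3,4-trimethoxybenzaldehyde | COc1cc(O)c(C=O)c(OC)c1OC | intermediate
3 | benzyl bromide | BrCc1ccccc1 | starting material
4 | 6-(benzyloxy)-2,3,4-trimethoxybenzaldehyde | COc1cc(OCc2ccccc2)c(C=O)c(OC)c1OC | intermediate
5 | [6-(benzyloxy)-2,3,4-trimethoxyphenyl]methanol | COc1cc(OCc2ccccc2)c(CO)c(OC)c1OC | intermediate
6 | 6-hydroxy-2,3,4-trimethoxybenzoic acid | COc1cc(O)c(C(=O)O)c(OC)c1OC | intermediate
7 | methyl 6-hydroxy-2,3,4-trimethoxybenzoate | COC(=O)c1c(O)cc(OC)c(OC)c1OC | intermediate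
8 | methyl 6-{[6-(benzyloxy)-2,3,4-trimethoxyphenyl]methoxy}-2,3,4-trimethoxybenzoate | COC(=O)c1c(OCc2c(OCc3ccccc3)cc(OC)c(OC)c2OC)cc(OC)c(OC)c1OC | intermediate
9 | lithium 2-[6-(benzyloxy)-2,3,4-trimethoxyphenyl]-4,5,6-trimethoxy-1-benzofuran-3-olate | [Li+].COc1cc2oc(-c3c(OCc4ccccc4)cc(OC)c(OC)c3OC)c([O-])c2c(OC)c1OC | intermediate
10 | tert-butyl({2-[6-(benzyloxy)-2,3,4-trimethoxyphenyl]-4,5,6-trimethoxy-1-benzofuran-3-yl}oxy)dimethylsilane | COc1cc2oc(-c3c(OCc4ccccc4)cc(OC)c(OC)c3OC)c(O[Si](C)(C)C(C)(C)C)c2c(OC)c1OC | intermediate
11 | bromoform | BrC(Br)Br | starting material
12 | tert-butyl({1a-[6-(benzyloxy)-2,3,4-trimethoxyphenyl]-1,1-dibromo-4,5,6-trimethoxy-1a,6b-dihydro-1H-cyclopropa[b][1]benzofuran-6b-yl}oxy)dimethylsilane (racemic, cis-fused) | COc1cc2OC3(c4c(OCc5ccccc5)cc(OC)c(OC)c4OC)C(Br)(Br)C3(O[Si](C)(C)C(C)(C)C)c2c(OC)c1OC | intermediate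
13 | 2-[6-(benzyloxy)-2,3,4-trimethoxyphenyl]-3-bromo-4-[(tert-butyldimethylsilyl)oxy]-5,6,7-trimethoxy-1-benzopyrylium bromide | COc1cc2[o+]c(-c3c(OCc4ccccc4)cc(OC)c(OC)c3OC)c(Br)c(O[Si](C)(C)C(C)(C)C)c2c(OC)c1OC.[Br-] | intermediate
14 | 2-[6-(benzyloxy)-2,3,4-trimethoxyphenyl]-3-bromo-5,6,7-trimethoxy-4H-chromen-4-one | COc1cc(OCc2ccccc2)c(-c2oc3cc(OC)c(OC)c(OC)c3c(=O)c2Br)c(OC)c1OC | intermediate
15 | 2-(6-hydroxy-2,3,4-trimethoxyphenyl)-5,6,7-trimethoxy-4H-chromen-4-one | COc1cc(O)c(-c2cc(=O)c3c(OC)c(OC)c(OC)cc3o2)c(OC)c1OC | intermediate
16 | 5-hydroxy-2-(6-hydroxy-2,3,4-trimethoxyphenyl)-6,7-dimethoxy-4H-chromen-4-one | COc1cc(O)c(-c2cc(=O)c3c(O)c(OC)c(OC)cc3o2)c(OC)c1OC | target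

## Step count and least certain steps

Total step count: 10. Longest linear sequence: 8 steps (1 → 2 → 4 → 5 → 8 → 10 → 14 → 15 → 16); the ring A arm 1 → 2 → 6 → 7 → 8 is equally long up to 8.

**Step 8 (key step).** The most likely failure is loss of the silyl group to tert-butoxide before the carbene adds. The freed enolate would then be C-alkylated by the carbene at C2 (a Reimer–Tiemann-type path that ends in a dibromomethyl ketone, not in ring expansion). Slow addition to the crowded tetrasubstituted double bond, shielded by the twisted ring B, is the second risk. The fallback gives up the ring expansion and closes ring C by oxidative cyclisation of a chalcone. It sets out from 1 and 4. Phenol 1 is acetylated ortho to the hydroxyl with acetic acid and BF3·OEt2 (Friedel–Crafts) to 1-(6-hydroxy-2,3,4-trimethoxyphenyl)ethan-1-one F1. Claisen–Schmidt condensation of F1 with 4 (KOH, EtOH) gives (E)-3-[6-(benzyloxy)-2,3,4-trimethoxyphenyl]-1-(6-hydroxy-2,3,4-trimethoxyphenyl)prop-2-en-1-one F2. Catalytic I2 in DMSO at 120 °C closes and dehydrogenates it to 2-[6-(benzyloxy)-2,3,4-trimethoxyphenyl]-5,6,7-trimethoxy-4H-chromen-4-one F3 (the same substance as A6). Hydrogenolysis of the benzyl ether under the conditions of step 9 returns to the route at 15.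

**Step 7.** The most likely failure is incomplete benzylic deprotonation, because the electron-rich ring B lowers the acidity of the CH2 group. Competing deprotonation at the protecting benzyl group with Wittig rearrangement and incomplete O-silylation of the crowded enolate are further risks. The fallback forms the benzofuranone by Friedel–Crafts acylation in place of a carbanion and sets out from 4 and 1. Addition of chloroform to 4 with DBU gives 1-[6-(benzyloxy)-2,3,4-trimethoxyphenyl]-2,2,2-trichloroethan-1-ol F4. In a Jocic–Reeve reaction with the sodium phenoxide of 1 (NaOH, aqueous DME), the dichloroepoxide derived from F4 is opened at the benzylic carbon to give 2-[6-(benzyloxy)-2,3,4-trimethoxyphenyl]-2-(3,4,5-trimethoxyphenoxy)acetic acid F5. Trifluoroacetic anhydride in CH2Cl2 closes F5 ortho to the ether oxygen to 2-[6-(benzyloxy)-2,3,4-trimethoxyphenyl]-4,5,6-trimethoxy-1-benzofuran-3(2H)-one F6. Soft enolisation and silylation (TBSOTf, Et3N, CH2Cl2) return to the route at 10.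

**Step 4.** The most likely failure is chlorination of the free ring position by hypochlorous acid that escapes the scavenger, oxidative degradation of the electron-rich phenol, or decarboxylation during isolation. The fallback introduces the carboxyl group without an oxidant: Kolbe–Schmitt carboxylation of 1 (K2CO3, CO2 under pressure, 150 °C, then cold acidification). It sets out from 1 and comes back at 6 without a new intermediate.

**Step 6.** The most likely failure is ionisation of the activated oxyphosphonium intermediate of 5, followed by capture at a ring carbon of the phenol or by the hydrazide, or slow reaction of the hydrogen-bonded phenol. The fallback is a Williamson alkylation. It sets out from 5, which is converted with methanesulfonyl chloride, Et3N and LiCl in THF at 0 °C into 1-(benzyloxy)-2-(chloromethyl)-3,4,5-trimethoxybenzene F7, used at once without purification. Reaction of F7 with 7 (K2CO3, DMF) comes back to the route at 8.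

**Step 10.** The most likely failure is loss of a second methyl group, either at O6 next to the boron-bound O5 or at the crowded central 3'-methoxy group, since the free 6'-phenol consumes reagent and makes the stoichiometry harder to control. The fallback moves the Lewis acid step ahead of the hydrogenolysis and merges it with debenzylation. It sets out from 14, which with BCl3 and pentamethylbenzene in CH2Cl2 at −78 °C loses the benzyl group and the chelated methyl group to give 3-bromo-5-hydroxy-2-(6-hydroxy-2,3,4-trimethoxyphenyl)-6,7-dimethoxy-4H-chromen-4-one F8. Hydrodebromination of F8 with sodium formate and catalytic Pd(PPh3)4 (zerovalent palladium) in DMF at 80 °C, which cannot saturate the C2=C3 bond, comes back to the route at 16.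

## Further compounds

F1 | step 8 | 1-(6-hydroxy-2,3,4-trimethoxyphenyl)ethan-1-one | CC(=O)c1c(O)cc(OC)c(OC)c1OC
F2 | step 8 | (E)-3-[6-(benzyloxy)-2,3,4-trimethoxyphenyl]-1-(6-hydroxy-2,3,4-trimethoxyphenyl)prop-2-en-1-one | COc1cc(OCc2ccccc2)c(/C=C/C(=O)c2c(O)cc(OC)c(OC)c2OC)c(OC)c1OC
F3 | step 8 | 2-[6-(benzyloxy)-2,3,4-trimethoxyphenyl]-5,6,7-trimethoxy-4H-chromen-4-one | COc1cc(OCc2ccccc2)c(-c2cc(=O)c3c(OC)c(OC)c(OC)cc3o2)c(OC)c1OC
F4 | step 7 | 1-[6-(benzyloxy)-2,3,4-trimethoxyphenyl]-2,2,2-trichloroethan-1-ol (racemic) | COc1cc(OCc2ccccc2)c(C(O)C(Cl)(Cl)Cl)c(OC)c1OC
F5 | step 7 | 2-[6-(benzyloxy)-2,3,4-trimethoxyphenyl]-2-(3,4,5-trimethoxyphenoxy)acetic acid (racemic) | COc1cc(OC(C(=O)O)c2c(OCc3ccccc3)cc(OC)c(OC)c2OC)cc(OC)c1OC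
F6 | step 7 | 2-[6-(benzyloxy)-2,3,4-trimethoxyphenyl]-4,5,6-trimethoxy-1-benzofuran-3(2H)-one (racemic) | COc1cc2OC(c3c(OCc4ccccc4)cc(OC)c(OC)c3OC)C(=O)c2c(OC)c1OC
F0 | step 4 | none | none
F7 | step 6 | 1-(benzyloxy)-2-(chloromethyl)-3,4,5-trimethoxybenzene | COc1cc(OCc2ccccc2)c(CCl)c(OC)c1OC
F8 | step 10 | 3-bromo-5-hydroxy-2-(6-hydroxy-2,3,4-trimethoxyphenyl)-6,7-dimethoxy-4H-chromen-4-one | COc1cc(O)c(-c2oc3cc(OC)c(OC)c(O)c3c(=O)c2Br)c(OC)c1OC
A1 | alternative 1 | 2-{2-hydroxy-3,4-dimethoxy-6-[(triisopropylsilyl)oxy]phenyl}-5,6,7-trimethoxy-4H-chromen-4-one | COc1cc2oc(-c3c(O)c(OC)c(OC)cc3O[Si](C(C)C)(C(C)C)C(C)C)cc(=O)c2c(OC)c1OC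
A2 | alternative 1 | 5,6,7-trimethoxy-2-{[(triisopropylsilyl)oxy]ethynyl}-4H-chromen-4-one | COc1cc2oc(C#CO[Si](C(C)C)(C(C)C)C(C)C)cc(=O)c2c(OC)c1OC
A3 | alternative 1 | 3,4-dimethoxycyclobut-2-en-1-one (racemic) | COC1=CC(=O)C1OC
A4 | alternative 2 | 2-[6-(benzyloxy)-2,3,4-trimethoxyphenyl]-5,7-dihydroxy-6-methoxy-4H-chromen-4-one | COc1cc(OCc2ccccc2)c(-c2cc(=O)c3c(O)c(OC)c(O)cc3o2)c(OC)c1OC
A5 | alternative 2 | methyl 6-[6-(benzyloxy)-2,3,4-trimethoxyphenyl]-2-(3-methoxy-2-oxopropyl)-4-oxo-4H-pyran-3-carboxylate | COCC(=O)Cc1oc(-c2c(OCc3ccccc3)cc(OC)c(OC)c2OC)cc(=O)c1C(=O)OC
A6 | alternative 3 | 2-[6-(benzyloxy)-2,3,4-trimethoxyphenyl]-5,6,7-trimethoxy-4H-chromen-4-one | COc1cc(OCc2ccccc2)c(-c2cc(=O)c3c(OC)c(OC)c(OC)cc3o2)c(OC)c1OC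
A7 | alternative 3 | 2-iodo-3,4,5-trimethoxyphenol | COc1cc(O)c(I)c(OC)c1OC
A8 | alternative 3 | 1-(benzyloxy)-2-ethynyl-3,4,5-trimethoxybenzene | COc1cc(OCc2ccccc2)c(C#C)c(OC)c1OC
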